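The plan rests on the cis-1,4 relationship of the two secondary oxygens of the seven-membered ring. O–C6 and O–C9 both lie on the α face and are joined through C7–C8. Both C–O bonds are therefore made at once by adding singlet oxygen across a C6=C7–C8=C9 diene. This gives a peroxide bridge, fixes C6 and C9 in one operation, and leaves a C7=C8 alkene placed for Markovnikov hydration at C8. The substrate is a trans-fused hydroazulene, 4β-(triethylsilyloxy)dauca-6,8-diene. It already holds C1, C4 and C5 and is built from (S)-terpinen-4-ol by ring contraction, conjugate allylation and ring-closing metathesis.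

Key step: step 10

Numbering and faces: daucane numbering is used throughout, also for the monocyclic precursors. C1 is the quaternary carbon with the methyl group, C2/C3 are CH2, C4 is the carbinol carbon with the isopropyl group, C5 is the ring-fusion CH, and C6–C10 are the other seven-ring carbons, with a methyl on C8. β is the face of the C1 methyl group and α is the face of H-5.

Assumption: 1 is used as enantiopure (S)-(+)-terpinen-4-ol. C4 is the only source of absolute configuration, so a lot of lower enantiomeric purity would pass its ee on to 26.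

Design note: the C4 hydroxyl is carried as its triethylsilyl ether from step 1 to step 16. The ether prevents hemiketal formation after ring cleavage, shields the β face in steps 4 and 10, removes a hydrogen-bond donor for singlet oxygen, and leaves together with the other silyl groups.

Step 1
Reactants: 1 (S)-(+)-terpinen-4-ol
Product: 2 (S)-terpinen-4-ol triethylsilyl ether
Conditions: TESOTf, 2,6-lutidine, CH2Cl2, 0 °C to rt
Reagents that add atoms: triethylsilyl trifluoromethanesulfonate, CC[Si](CC)(CC)OS(=O)(=O)C(F)(F)F
Why: Silylation with a silyl triflate and a hindered pyridine base is the standard way to cap a crowded tertiary alcohol and touches neither the alkene nor the C4 stereocentre.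

Step 2
Reactants: 2 (S)-terpinen-4-ol triethylsilyl ether
Product: 4 (S)-3-isopropyl-6-oxo-3-(triethylsilyloxy)heptanal, via secondary ozonide 3 (not isolated)
Conditions: O3, CH2Cl2, −78 °C; then PPh3, −78 °C to rt
Reagents that add atoms: ozone, [O-][O+]=O
Why: Ozonolysis with reductive work-up cleaves the only C=C bond to the 1,6-keto aldehyde, and the silyl ether and C4 are inert to ozone.

Step 3
Reactants: 4 (S)-3-isopropyl-6-oxo-3-(triethylsilyloxy)heptanal
Product: 5 (R)-5-isopropyl-2-methyl-5-(triethylsilyloxy)cyclopent-1-ene-1-carbaldehyde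
Conditions: piperidine (cat.), AcOH (cat.), toluene, 60 °C
Reagents that add atoms: none
Why: In this amine/acid-catalysed intramolecular aldol condensation the aldehyde forms the enamine faster than the ketone, its α-carbon (C5) closes onto the methyl ketone carbon (C1) in a five-ring closure helped by the quaternary C4 (Thorpe–Ingold effect), and dehydration gives the formylcyclopentene without touching C4 (the descriptor changes from S to R only through CIP priorities).

Step 4
Reactants: 5 (R)-5-isopropyl-2-methyl-5-(triethylsilyloxy)cyclopent-1-ene-1-carbaldehyde; 6 allylmagnesium bromide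
Product: 8 (1R,2R,5R)-2-allyl-5-isopropyl-2-methyl-5-(triethylsilyloxy)cyclopentane-1-carbaldehyde (formyl; methyl; silyloxy all β; allyl and isopropyl α), via trimethylsilyl enol ether 7 (not isolated)
Conditions: 6 premixed with CuBr·SMe2, THF, −78 °C; 5, TMSCl, −78 °C; then 1 M HCl, THF, 0 °C
Reagents that add atoms: chlorotrimethylsilane, C[Si](C)(C)Cl (its silyl group stays in 7 only)
Why: In this TMSCl-accelerated conjugate addition of an allylcopper reagent the pseudo-axial β-silyloxy group at C4 covers the β face so that allyl should bond to C1 from the α face (methyl ends β), silyl trapping keeps the enolate from expelling the C4 silyloxy group, and protonation of the enol ether at C5 from the α face, away from the two pseudo-axial β groups, places the formyl group pseudo-equatorial and β, which is also the more stable arrangement.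

Step 5
Reactants: 8 (1R,2R,5R)-2-allyl-5-isopropyl-2-methyl-5-(triethylsilyloxy)cyclopentane-1-carbaldehyde; 9 2-methylallylmagnesium chloride
Product: 10 1-[(1S,2R,5R)-2-allyl-5-isopropyl-2-methyl-5-(triethylsilyloxy)cyclopentyl]-3-methylbut-3-en-1-ol (both C6 epimers)
Conditions: THF, −78 °C; aq. NH4Cl
Reagents that add atoms: none
Why: Grignard 1,2-addition of the very nucleophilic allylic reagent at low temperature outruns enolisation of the aldehyde, and the new C6 carbinol centre may form as a mixture because it is erased in step 7.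

Step 6
Reactants: 10 1-[(1S,2R,5R)-2-allyl-5-isopropyl-2-methyl-5-(triethylsilyloxy)cyclopentyl]-3-methylbut-3-en-1-ol
Product: 11 4β-(triethylsilyloxy)dauc-8-en-6-ol (trans-fused; 1β-methyl; 5α-H; both C6 epimers)
Conditions: Grubbs second-generation catalyst (cat.), CH2Cl2, 40 °C
Reagents that add atoms: none
Why: Ring-closing metathesis joins the monosubstituted and the 1,1-disubstituted alkene, which sit trans-diequatorial on the cyclopentane, to the trisubstituted C8=C9 cycloheptene, a closure well established for hydroazulenes, and no stereocentre changes.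

Step 7
Reactants: 11 4β-(triethylsilyloxy)dauc-8-en-6-ol
Product: 12 4β-(triethylsilyloxy)dauc-8-en-6-one
Conditions: Dess–Martin periodinane, NaHCO3, CH2Cl2, 0 °C to rt
Reagents that add atoms: none
Why: Buffered Dess–Martin oxidation converts both C6 epimers into one ketone under near-neutral conditions, so the β,γ-alkene stays out of conjugation, C5 is not epimerised and the β-silyloxy group is not eliminated.

Step 8
Reactants: 12 4β-(triethylsilyloxy)dauc-8-en-6-one
Product: 14 4β-(triethylsilyloxy)dauca-6,8-dien-6-yl trifluoromethanesulfonate, via potassium dienolate 13 (not isolated)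
Conditions: KHMDS, THF, −78 °C; then PhNTf2, −78 to 0 °C
Reagents that add atoms: N-phenylbis(trifluoromethanesulfonimide), O=S(=O)(N(c1ccccc1)S(=O)(=O)C(F)(F)F)C(F)(F)F; potassium bis(trimethylsilyl)amide, C[Si](C)(C)[N-][Si](C)(C)C.[K+] (potassium stays in 13 only)
Why: In this enol triflate formation the base removes a C7 hydrogen, which is both α to the ketone and allylic and far more accessible than H-5, so the through-conjugated dienolate forms and is sulfonylated on oxygen with C5 and the C4 silyloxy group untouched.

Step 9
Reactants: 14 4β-(triethylsilyloxy)dauca-6,8-dien-6-yl trifluoromethanesulfonate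
Product: 15 4β-(triethylsilyloxy)dauca-6,8-diene
Conditions: Pd(OAc)2 (cat.), PPh3 (cat.), HCO2H, n-Bu3N, DMF, 50 °C
Reagents that add atoms: none
Why: Palladium-catalysed formate reduction of a dienyl triflate (oxidative addition, formate exchange, decarboxylation, reductive elimination) replaces OTf by H without moving the double bonds, and the moderate temperature keeps 1,5-hydrogen shifts in the cycloheptadiene slow.

Step 10
Reactants: 15 4β-(triethylsilyloxy)dauca-6,8-diene; 16 dioxygen
Product: 17 6α,9α-epidioxy-4β-(triethylsilyloxy)dauc-7-ene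
Conditions: O2 (bubbled), tetraphenylporphyrin (cat.), CH2Cl2, visible light, −20 °C
Reagents that add atoms: none
Why: The excited sensitiser converts 16 into singlet oxygen, which adds to the termini C6 and C9 of the ring-held s-cis diene in a concerted, suprafacial [4+2] cycloaddition, the closest known chemistry being the photooxygenation of cyclohepta-1,3-dienes to their bicyclic endoperoxides. The one new ring, the six-membered 1,2-dioxine O–C6–C7=C8–C9–O, is closed by cycloaddition with both C–O bonds formed in the same event, which turns the cycloheptadiene into a 6,7-dioxabicyclo[3.2.2]non-8-ene and makes the two oxygens cis by necessity. C6 and C9 are both fixed by the face that oxygen takes: the trans ring fusion locks the cycloheptadiene as an envelope whose flap C1 points to the β side and bears the axial β-methyl group, and the pseudo-axial 4β-silyloxy group covers C6 from the same side, so attack should occur from the α face. The competing element is the α-isopropyl group at C4, but it is pseudo-equatorial and can turn its methine hydrogen toward C6, and masking the 4β-hydroxyl also removes a hydrogen-bond donor that could draw singlet oxygen to the β face. The step further needs chemoselectivity for cycloaddition over the Schenck ene reaction at the C8 methyl group, C10 and C5, which the coplanar cisoid diene, the aprotic solvent and the low temperature should secure. Regiochemistry is not an issue because only one conjugated diene is present, and the silyl ether is inert to singlet oxygen.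

Step 11
Reactants: 17 6α,9α-epidioxy-4β-(triethylsilyloxy)dauc-7-ene
Product: 18 4β-(triethylsilyloxy)dauc-7-ene-6α,9α-diol
Conditions: Zn, AcOH, CH2Cl2, 0 °C to rt
Reagents that add atoms: none
Why: Zinc in acetic acid reduces only the weak O–O bond, the standard conversion of bicyclic endoperoxides into cis-2-ene-1,4-diols, so both C–O bonds and their α configuration are kept.

Step 12
Reactants: 18 4β-(triethylsilyloxy)dauc-7-ene-6α,9α-diol
Product: 19 9α-(tert-butyldimethylsilyloxy)-4β-(triethylsilyloxy)dauc-7-en-6α-ol
Conditions: TBSCl (1.05 equiv), imidazole, DMF, 0 °C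
Reagents that add atoms: tert-butyldimethylsilyl chloride, CC(C)(C)[Si](C)(C)Cl
Why: This silyl chloride/imidazole silylation relies on steric differentiation, since the C9 hydroxyl has the C10 methylene as neighbour whereas the C6 hydroxyl is flanked by C5 and the α-isopropyl group, so one equivalent should react at C9 only.

Step 13
Reactants: 20 4-hydroxybenzoic acid
Product: 22 4-(tert-butyldimethylsilyloxy)benzoic acid, via bis-silylated acid 21 (not isolated)
Conditions: TBSCl (2.2 equiv), imidazole, DMF, rt; then AcOH/THF/H2O, rt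
Reagents that add atoms: tert-butyldimethylsilyl chloride, CC(C)(C)[Si](C)(C)Cl
Why: Exhaustive silylation followed by selective hydrolysis of the much more labile silyl ester is the usual way to a phenol-protected hydroxybenzoic acid.

Step 14
Reactants: 19 9α-(tert-butyldimethylsilyloxy)-4β-(triethylsilyloxy)dauc-7-en-6α-ol; 22 4-(tert-butyldimethylsilyloxy)benzoic acid
Product: 23 9α-(tert-butyldimethylsilyloxy)-4β-(triethylsilyloxy)dauc-7-en-6α-yl 4-(tert-butyldimethylsilyloxy)benzoate
Conditions: DCC, DMAP, CH2Cl2, rt to 40 °C
Reagents that add atoms: none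
Why: Steglich esterification through the O-acylisourea and the acylpyridinium ion acylates the only free hydroxyl at oxygen, so C6 keeps its α configuration.

Step 15
Reactants: 23 9α-(tert-butyldimethylsilyloxy)-4β-(triethylsilyloxy)dauc-7-en-6α-yl 4-(tert-butyldimethylsilyloxy)benzoate; 16 dioxygen
Product: 25 9α-(tert-butyldimethylsilyloxy)-8β-hydroxy-4β-(triethylsilyloxy)daucan-6α-yl 4-(tert-butyldimethylsilyloxy)benzoate, via C8 hydroperoxide 24 (not isolated)
Conditions: Co(acac)2 (cat.), PhSiH3, O2 (1 atm), THF, rt; then PPh3
Reagents that add atoms: none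
Why: Mukaiyama hydration (hydrogen-atom transfer from a cobalt hydride to C7, capture of the tertiary C8 radical by oxygen, reduction of the peroxide) gives the Markovnikov alcohol, and the radical should be trapped on the β face, anti to the vicinal α-silyloxy group at C9 and the 1,3-related α-aroyloxy group at C6, which sets C8 with its hydroxyl β and trans to O–C9.

Step 16
Reactants: 25 9α-(tert-butyldimethylsilyloxy)-8β-hydroxy-4β-(triethylsilyloxy)daucan-6α-yl 4-(tert-butyldimethylsilyloxy)benzoate
Product: 26 4β,8β,9α-trihydroxydaucan-6α-yl 4-hydroxybenzoate (CNP0197754.1)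
Conditions: HF·pyridine, pyridine, THF, 0 °C to rt
Reagents that add atoms: none
Why: Fluoride-driven cleavage of all three silyl ethers with buffered HF·pyridine is non-basic, so the C6 ester should neither migrate to the cis C9 hydroxyl nor hydrolyse, and no stereocentre is touched.

Compound list
(The SMILES of 3 leaves the ozonide bridgeheads open, those of 7 and F5 leave the enol ether geometry open, and those of 10, 11 and F3 leave C6 open, all on purpose.)

1 | (S)-(+)-terpinen-4-ol | CC(C)[C@]1(O)CCC(C)=CC1 | starting material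
2 | (S)-terpinen-4-ol triethylsilyl ether | CC(C)[C@]1(O[Si](CC)(CC)CC)CCC(C)=CC1 | intermediate
3 | secondary ozonide of 2 | CC(C)[C@]1(O[Si](CC)(CC)CC)CCC2(C)OOC(O2)C1 | intermediate
4 | (S)-3-isopropyl-6-oxo-3-(triethylsilyloxy)heptanal | CC(C)[C@](CC=O)(O[Si](CC)(CC)CC)CCC(C)=O | intermediate
5 | (R)-5-isopropyl-2-methyl-5-(triethylsilyloxy)cyclopent-1-ene-1-carbaldehyde | CC(C)[C@]1(O[Si](CC)(CC)CC)CCC(C)=C1C=O | intermediate
6 | allylmagnesium bromide | C=CC[Mg]Br | starting material
7 | trimethylsilyl enol ether of 8 | CC(C)[C@]1(O[Si](CC)(CC)CC)CC[C@](C)(CC=C)C1=CO[Si](C)(C)C | intermediate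
8 | (1R,2R,5R)-2-allyl-5-isopropyl-2-methyl-5-(triethylsilyloxy)cyclopentane-1-carbaldehyde | CC(C)[C@]1(O[Si](CC)(CC)CC)CC[C@](C)(CC=C)[C@H]1C=O | intermediate
9 | 2-methylallylmagnesium chloride | CC(=C)C[Mg]Cl | starting material
10 | 1-[(1S,2R,5R)-2-allyl-5-isopropyl-2-methyl-5-(triethylsilyloxy)cyclopentyl]-3-methylbut-3-en-1-ol, both C6 epimers | CC(C)[C@]1(O[Si](CC)(CC)CC)CC[C@](C)(CC=C)[C@H]1C(O)CC(C)=C | intermediate
11 | 4β-(triethylsilyloxy)dauc-8-en-6-ol, both C6 epimers | CC(C)[C@]1(O[Si](CC)(CC)CC)CC[C@]2(C)CC=C(C)CC(O)[C@H]21 | intermediate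
12 | 4β-(triethylsilyloxy)dauc-8-en-6-one | CC(C)[C@]1(O[Si](CC)(CC)CC)CC[C@]2(C)CC=C(C)CC(=O)[C@H]21 | intermediate
13 | potassium 6,8-dienolate of 12 | CC(C)[C@]1(O[Si](CC)(CC)CC)CC[C@]2(C)CC=C(C)C=C([O-])[C@H]21.[K+] | intermediate
14 | 4β-(triethylsilyloxy)dauca-6,8-dien-6-yl trifluoromethanesulfonate | CC(C)[C@]1(O[Si](CC)(CC)CC)CC[C@]2(C)CC=C(C)C=C(OS(=O)(=O)C(F)(F)F)[C@H]21 | intermediate
15 | 4β-(triethylsilyloxy)dauca-6,8-diene | CC(C)[C@]1(O[Si](CC)(CC)CC)CC[C@]2(C)CC=C(C)C=C[C@H]21 | intermediate
16 | dioxygen | O=O | starting material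
17 | 6α,9α-epidioxy-4β-(triethylsilyloxy)dauc-7-ene | CC(C)[C@]1(O[Si](CC)(CC)CC)CC[C@]2(C)C[C@H](O3)C(C)=C[C@H](O3)[C@H]21 | intermediate
18 | 4β-(triethylsilyloxy)dauc-7-ene-6α,9α-diol | CC(C)[C@]1(O[Si](CC)(CC)CC)CC[C@]2(C)C[C@H](O)C(C)=C[C@H](O)[C@H]21 | intermediate
19 | 9α-(tert-butyldimethylsilyloxy)-4β-(triethylsilyloxy)dauc-7-en-6α-ol | CC(C)[C@]1(O[Si](CC)(CC)CC)CC[C@]2(C)C[C@H](O[Si](C)(C)C(C)(C)C)C(C)=C[C@H](O)[C@H]21 | intermediate
20 | 4-hydroxybenzoic acid | OC(=O)c1ccc(O)cc1 | starting material
21 | tert-butyldimethylsilyl 4-(tert-butyldimethylsilyloxy)benzoate | CC(C)(C)[Si](C)(C)OC(=O)c1ccc(O[Si](C)(C)C(C)(C)C)cc1 | intermediate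
22 | 4-(tert-butyldimethylsilyloxy)benzoic acid | OC(=O)c1ccc(O[Si](C)(C)C(C)(C)C)cc1 | intermediate
23 | 9α-(tert-butyldimethylsilyloxy)-4β-(triethylsilyloxy)dauc-7-en-6α-yl 4-(tert-butyldimethylsilyloxy)benzoate | CC(C)[C@]1(O[Si](CC)(CC)CC)CC[C@]2(C)C[C@H](O[Si](C)(C)C(C)(C)C)C(C)=C[C@H](OC(=O)c3ccc(O[Si](C)(C)C(C)(C)C)cc3)[C@H]21 | intermediate
24 | 8β-hydroperoxide corresponding to 25 | CC(C)[C@]1(O[Si](CC)(CC)CC)CC[C@]2(C)C[C@H](O[Si](C)(C)C(C)(C)C)[C@@](C)(OO)C[C@H](OC(=O)c3ccc(O[Si](C)(C)C(C)(C)C)cc3)[C@H]21 | intermediate
25 | 9α-(tert-butyldimethylsilyloxy)-8β-hydroxy-4β-(triethylsilyloxy)daucan-6α-yl 4-(tert-butyldimethylsilyloxy)benzoate | CC(C)[C@]1(O[Si](CC)(CC)CC)CC[C@]2(C)C[C@H](O[Si](C)(C)C(C)(C)C)[C@@](C)(O)C[C@H](OC(=O)c3ccc(O[Si](C)(C)C(C)(C)C)cc3)[C@H]21 | intermediate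
26 | 4β,8β,9α-trihydroxydaucan-6α-yl 4-hydroxybenzoate (CNP0197754.1) | CC(C)[C@]1(O)CC[C@]2(C)C[C@H](O)[C@@](C)(O)C[C@H](OC(=O)c3ccc(O)cc3)[C@H]21 | target

Total step count: 16
Longest linear sequence: 15 (steps 1–12 and 14–16; step 13 is a one-step side branch)

Steps most likely to fail

1. Step 10. Singlet oxygen may also attack from the β face, or it may abstract hydrogen at the C8 methyl group or C10 (ene pathway) instead of adding across the diene. The fallback sets out from 15 and comes back at 23.
   - The more electron-rich trisubstituted C8=C9 bond of 15 is epoxidised with mCPBA (NaHCO3, CH2Cl2, −20 °C). This oxidant is much bulkier than singlet oxygen and should respond more strongly to the β-methyl and β-silyloxy shielding. It should give 8α,9α-epoxy-4β-(triethylsilyloxy)dauc-6-ene F1.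
   - This vinyl epoxide is opened with acid 22 under Pd(PPh3)4 catalysis (THF, 0 °C). Palladium ionises the allylic C8–O bond with inversion, and the carboxylate attacks the distal C6 terminus anti to the metal. The net result is the known cis-1,4 addition, giving 9α-hydroxy-4β-(triethylsilyloxy)dauc-7-en-6α-yl 4-(tert-butyldimethylsilyloxy)benzoate F2.
   - Silylation of the C9 hydroxyl (TBSCl, imidazole, DMF) then gives 23.

2. Step 4. The allyl metal may add 1,2 to the formyl group, the enolate may lose the C4 silyloxy group by β-elimination before it is trapped, or the α-face preference may be too small. The fallback sets out from 5 and comes back at 12. It changes the acceptor from an enal to a hindered enone, the substrate class for which allylcopper conjugate additions are best established and in which carbonyl attack is blocked.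
   - Reagent 9 is added first to 5 (THF, −78 °C) to give the dienol 1-[(R)-5-isopropyl-2-methyl-5-(triethylsilyloxy)cyclopent-1-enyl]-3-methylbut-3-en-1-ol F3.
   - Buffered Dess–Martin oxidation gives the corresponding cyclopentenyl ketone F4.
   - The allylcopper reagent from 6 with TMSCl (THF, −78 °C) gives the trimethylsilyl enol ether F5, which dilute acid hydrolyses to the trans-disubstituted ketone F6.
   - Ring-closing metathesis of F6 gives 12 directly, so the step count does not change.

3. Step 15. Hydrogen-atom transfer to the hindered alkene between two oxygenated carbons may be slow, and the small oxygen molecule may capture the planar C8 radical with poor facial selectivity. The fallback sets out from 23 and comes back at 25.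
   - Dihydroxylation with OsO4 (cat.) and NMO (acetone/H2O) uses a large reagent that adds anti to allylic oxygen substituents. It should therefore add from the β face and give the 7β,8β-diol F7.
   - The secondary C7 hydroxyl alone is thioacylated with phenyl chlorothionoformate (DMAP, CH2Cl2) to give the 7-O-phenoxythiocarbonyl derivative F8.
   - Barton–McCombie deoxygenation (Bu3SnH, AIBN, toluene, 80 °C) removes the C7 oxygen and gives 25 with the 8β-hydroxyl in place.

Further compounds
F1 | step 10 | 8α,9α-epoxy-4β-(triethylsilyloxy)dauc-6-ene | CC(C)[C@]1(O[Si](CC)(CC)CC)CC[C@]2(C)C[C@@H]3O[C@]3(C)C=C[C@H]21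
F2 | step 10 | 9α-hydroxy-4β-(triethylsilyloxy)dauc-7-en-6α-yl 4-(tert-butyldimethylsilyloxy)benzoate | CC(C)[C@]1(O[Si](CC)(CC)CC)CC[C@]2(C)C[C@H](O)C(C)=C[C@H](OC(=O)c3ccc(O[Si](C)(C)C(C)(C)C)cc3)[C@H]21
F3 | step 4 | 1-[(R)-5-isopropyl-2-methyl-5-(triethylsilyloxy)cyclopent-1-enyl]-3-methylbut-3-en-1-ol | CC(C)[C@]1(O[Si](CC)(CC)CC)CCC(C)=C1C(O)CC(C)=C
F4 | step 4 | 1-[(R)-5-isopropyl-2-methyl-5-(triethylsilyloxy)cyclopent-1-enyl]-3-methylbut-3-en-1-one | CC(C)[C@]1(O[Si](CC)(CC)CC)CCC(C)=C1C(=O)CC(C)=C
F5 | step 4 | trimethylsilyl enol ether of F6 | CC(C)[C@]1(O[Si](CC)(CC)CC)CC[C@](C)(CC=C)C1=C(O[Si](C)(C)C)CC(C)=C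
F6 | step 4 | 1-[(1R,2R,5R)-2-allyl-5-isopropyl-2-methyl-5-(triethylsilyloxy)cyclopentyl]-3-methylbut-3-en-1-one | CC(C)[C@]1(O[Si](CC)(CC)CC)CC[C@](C)(CC=C)[C@H]1C(=O)CC(C)=C
F7 | step 15 | 9α-(tert-butyldimethylsilyloxy)-7β,8β-dihydroxy-4β-(triethylsilyloxy)daucan-6α-yl 4-(tert-butyldimethylsilyloxy)benzoate | CC(C)[C@]1(O[Si](CC)(CC)CC)CC[C@]2(C)C[C@H](O[Si](C)(C)C(C)(C)C)[C@@](C)(O)[C@@H](O)[C@H](OC(=O)c3ccc(O[Si](C)(C)C(C)(C)C)cc3)[C@H]21
F8 | step 15 | 7-O-phenoxythiocarbonyl derivative of F7 | CC(C)[C@]1(O[Si](CC)(CC)CC)CC[C@]2(C)C[C@H](O[Si](C)(C)C(C)(C)C)[C@@](C)(O)[C@@H](OC(=S)Oc4ccccc4)[C@H](OC(=O)c3ccc(O[Si](C)(C)C(C)(C)C)cc3)[C@H]21
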